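The route rests on cutting the C1–C9 and C10–C11 bonds of the gem-dimethylcyclobutane (C1, C9, C10, C11; caryophyllane numbering). Because C1–C9 is shared with the nine-membered carbocycle (C1–C9), this cut opens both rings. In the forward sense, one intramolecular enone–alkene [2+2] photocycloaddition closes the four- and nine-membered rings together and sets C1; C9 is then corrected by equilibration. The precursor is a ring A/B chroman-dione carrying, on adjacent trans-related pyran carbons, a homoprenyl chain (at C4, beside the methyl) and a 3-oxopent-4-enyl chain (at C5). It is assembled by a Knoevenagel/hetero-Diels–Alder reaction on mono-epoxidised (E)-geranylacetone.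

Key step: step 6

Atom labels: terpenoid carbons carry caryophyllane numbers (C1, C9 ring-fusion CH; C4 O-bearing quaternary C; C5 its CH neighbour; C8 carbonyl/methylidene carbon; C10 cyclobutane CH2; C11 CMe2). C1' is the isobutyl-bearing CH, ring A the tetramethylcyclohexenedione, ring B the dihydropyran. Chromene locants (C2 = C4, C3 = C5, C4 = C1') appear only in names.

Remark 1: the terpenoid part of the photosubstrate is geranylacetone plus one carbon (C10). C10 is added at the methyl group through the kinetic enolate, because an acid-type Mannich reaction would functionalise C7 instead.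

Remark 2: the vinyl ketone is irradiated at ≥350 nm. Ring A (a β-alkoxyenone with a long-wavelength tail, plus a non-enolisable ketone) and the saturated ketone that forms must stay unexcited.

Remark 3 (assumption): the hetero-Diels–Alder step is not expected to be strongly endo/exo selective and gives racemic material. The C1' epimer is therefore removed by chromatography, and the enantiomers are separated on a chiral phase at the stable methyl ketone stage.

Step 1
Reactants: 1 (E)-geranylacetone
Product: 3 racemic 9,10-epoxygeranylacetone, via bromohydrin 2 (not isolated)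
Conditions: NBS (1.05 equiv), THF–H2O, 0 °C; then K2CO3, MeOH, rt
Reagents that add atoms: water, O
Why: Terminal-selective bromohydrin formation (NBS in aqueous THF attacks the terminal isopropylidene alkene of polyprenoids in preference to the internal one) followed by Williamson-type closure masks the distal alkene; the new oxirane carbon is racemic and returns to sp2 in step 3.

Step 2
Reactants: 3 racemic 9,10-epoxygeranylacetone; 4 syncarpic acid; 5 isovaleraldehyde
Product: 7 racemic epoxy chroman-dione methyl ketone (rel-2R,3S,4R; both oxirane epimers), via alkylidene trione 6 (not isolated)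
Conditions: 4, 5 (1.2 equiv), EDDA (10 mol%), 4 Å MS, MeCN, rt; then 3 (2 equiv), 80 °C
Reagents that add atoms: none
Why: Domino Knoevenagel/inverse-demand hetero-Diels–Alder reaction: the symmetric, electron-poor oxadiene 6 should add to the only remaining trisubstituted alkene with O going to the more substituted C4; the E geometry is transferred suprafacially into the trans arms at C4/C5, whereas C1' depends on the endo/exo mode (isobutyl outside, C4-methyl and C5 chain endo gives the needed epimer), so both epimers are expected and the unwanted one is removed by chromatography; the product is racemic.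

Step 3
Reactants: 7 racemic epoxy chroman-dione methyl ketone
Product: 8 racemic chroman-dione methyl ketone with free homoprenyl chain (rel-2R,3S,4R)
Conditions: Zn dust, NaI, NaOAc, AcOH, 0 °C → rt
Reagents that add atoms: none
Why: Epoxide deoxygenation by iodide opening to the iodohydrin and zinc-induced reductive β-elimination should return the trisubstituted alkene; C11 carries two methyl groups so no alkene geometry is at stake, the oxirane epimers converge to one racemate and the three pyran stereocentres are untouched.

Step 4
Reactants: 8 racemic chroman-dione methyl ketone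
Product: 9 (2R,3S,4R)-chroman-dione methyl ketone
Conditions: preparative SFC, amylose tris(3,5-dimethylphenylcarbamate) phase, CO2/i-PrOH
Reagents that add atoms: none
Why: Resolution by chromatography on a polysaccharide chiral stationary phase should separate the enantiomers of this neutral, stable ketone; no stereocentre is made, and the (2R,3S,4R) antipode is to be identified by ECD or, at the latest, by correlation with the natural product.

Step 5
Reactants: 9 (2R,3S,4R)-chroman-dione methyl ketone
Product: 13 (2R,3S,4R)-chroman-dione vinyl ketone (photosubstrate), via lithium enolate 10 (not isolated), via Mannich base 11 (not isolated), via methiodide 12 (not isolated)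
Conditions: LDA, THF, −78 °C; Me2N=CH2+ I−, −78 → 0 °C; MeI, CH2Cl2–MeOH, rt; aq NaHCO3, CH2Cl2, rt
Reagents that add atoms: Eschenmoser's salt (N,N-dimethylmethylideneammonium iodide), C=[N+](C)C.[I-]
Why: Kinetic deprotonation of the methyl group (C7–H2 is more hindered and ring A has no enolisable hydrogen) followed by a Mannich reaction with Eschenmoser's salt, exhaustive N-methylation and E1cB (Hofmann-type) elimination should give the vinyl ketone, which is made directly before irradiation; no stereocentre is formed.

Step 6
Reactants: 13 (2R,3S,4R)-chroman-dione vinyl ketone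
Product: 15 (1R,4R,5S,9S,1'R)-tetracyclic C8 ketone (13-nor ketone of the target; trans-fused cyclobutane), via C9-epimeric photoadduct 14 (not isolated)
Conditions: hν (350–366 nm, cut-off λ > 340 nm), degassed MeCN, 0.5 mM, rt, to full conversion; concentrate; then t-BuOK (0.2 equiv), t-BuOH–THF, rt
Reagents that add atoms: none
Why: Proposed new method: n→π* excitation of the vinyl ketone and intersystem crossing give the triplet enone, whose β-carbon C10 should bond to the alkene at C11 (head-to-tail sense), leaving a 1,4-biradical at C9 (α-acyl) and C1 that collapses after spin inversion by C1–C9 bonding. The closest known reaction types are the intermolecular enone–isobutylene [2+2] photocycloaddition (same orientation, gem-dimethyl carbon on the β-carbon) and intramolecular [2+2] reactions of alkenyl vinyl ketones with two- to four-atom tethers; a tether that closes a nine-membered ring has no precedent. The cyclobutane closes by radical–radical recombination of the 1,4-biradical, and the nine-membered ring closes in the same C1–C9 event as a straight (fused, not bridged) macrocyclisation between the C4 and C5 arms, which sit trans on adjacent carbons of the half-chair pyran. C1 is set by the alkene face that the folded tether presents and is controlled only by the C4/C5 configuration of ring B, whereas C9 is set thermodynamically by the t-BuOK equilibration to the trans-fused ketone, as in the caryophyllene nor-ketone series. The step needs chemoselective excitation (≥350 nm, where only the vinyl ketone absorbs), straight over crossed regiochemistry (supported by the head-to-tail bias and by the lower strain of the fused bicycle) and the correct C1 face, together with high dilution against oligomerisation of the vinyl ketone.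

Step 7
Reactants: 15 (1R,4R,5S,9S,1'R)-tetracyclic C8 ketone
Product: 16 Tomentodione B
Conditions: Ph3PCH3Br, KOtBu, THF, 0 °C → rt
Reagents that add atoms: methyltriphenylphosphonium bromide, C[P+](c1ccccc1)(c1ccccc1)c1ccccc1.[Br-]
Why: Wittig methylenation: the C8 ketone is the only carbonyl open to the ylide (the ring-A ketone lies between two quaternary carbons and the other carbonyl is a vinylogous ester), and C9, already at its thermodynamic trans configuration, should not be at risk from the basic ylide.

Compound list

1 | (E)-geranylacetone, (5E)-6,10-dimethylundeca-5,9-dien-2-one | CC(C)=CCC/C(C)=C/CCC(C)=O | starting material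
2 | (E)-9-bromo-10-hydroxy-6,10-dimethylundec-5-en-2-one (racemic) | CC(C)(O)C(Br)CC/C(C)=C/CCC(C)=O | intermediate
3 | (E)-8-(3,3-dimethyloxiran-2-yl)-6-methyloct-5-en-2-one (9,10-epoxygeranylacetone, racemic) | CC1(C)OC1CC/C(C)=C/CCC(C)=O | intermediate
4 | syncarpic acid (2,2,4,4-tetramethylcyclohexane-1,3,5-trione) | CC1(C)C(=O)CC(=O)C(C)(C)C1=O | starting material
5 | isovaleraldehyde (3-methylbutanal) | CC(C)CC=O | starting material
6 | 2,2,4,4-tetramethyl-6-(3-methylbutylidene)cyclohexane-1,3,5-trione | CC(C)CC=C1C(=O)C(C)(C)C(=O)C(C)(C)C1=O | intermediate
7 | rel-(2R,3S,4R)-2-[2-(3,3-dimethyloxiran-2-yl)ethyl]-4-isobutyl-2,6,6,8,8-pentamethyl-3-(3-oxobutyl)-3,4-dihydro-2H-chromene-5,7(6H,8H)-dione; racemic, both oxirane epimers; C2-methyl, C3 chain and C4 isobutyl on one face of the pyran, C2 chain on the other (SMILES shows the enantiomer carried on) | CC(=O)CC[C@H]1[C@@H](CC(C)C)C2=C(O[C@]1(C)CCC3OC3(C)C)C(C)(C)C(=O)C(C)(C)C2=O | intermediate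
8 | rel-(2R,3S,4R)-4-isobutyl-2,6,6,8,8-pentamethyl-2-(4-methylpent-3-en-1-yl)-3-(3-oxobutyl)-3,4-dihydro-2H-chromene-5,7(6H,8H)-dione, racemate (SMILES shows the enantiomer carried on) | CC(=O)CC[C@H]1[C@@H](CC(C)C)C2=C(O[C@]1(C)CCC=C(C)C)C(C)(C)C(=O)C(C)(C)C2=O | intermediate
9 | (2R,3S,4R)-4-isobutyl-2,6,6,8,8-pentamethyl-2-(4-methylpent-3-en-1-yl)-3-(3-oxobutyl)-3,4-dihydro-2H-chromene-5,7(6H,8H)-dione, single enantiomer | CC(=O)CC[C@H]1[C@@H](CC(C)C)C2=C(O[C@]1(C)CCC=C(C)C)C(C)(C)C(=O)C(C)(C)C2=O | intermediate
10 | lithium enolate of 9 at the methyl group (lithium but-1-en-2-olate terminus) | [Li+].C=C([O-])CC[C@H]1[C@@H](CC(C)C)C2=C(O[C@]1(C)CCC=C(C)C)C(C)(C)C(=O)C(C)(C)C2=O | intermediate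
11 | (2R,3S,4R)-3-[5-(dimethylamino)-3-oxopentyl] analogue of 9 (Mannich base) | CN(C)CCC(=O)CC[C@H]1[C@@H](CC(C)C)C2=C(O[C@]1(C)CCC=C(C)C)C(C)(C)C(=O)C(C)(C)C2=O | intermediate
12 | trimethylammonium iodide of 11 (methiodide) | C[N+](C)(C)CCC(=O)CC[C@H]1[C@@H](CC(C)C)C2=C(O[C@]1(C)CCC=C(C)C)C(C)(C)C(=O)C(C)(C)C2=O.[I-] | intermediate
13 | (2R,3S,4R)-4-isobutyl-2,6,6,8,8-pentamethyl-2-(4-methylpent-3-en-1-yl)-3-(3-oxopent-4-en-1-yl)-3,4-dihydro-2H-chromene-5,7(6H,8H)-dione (photosubstrate) | C=CC(=O)CC[C@H]1[C@@H](CC(C)C)C2=C(O[C@]1(C)CCC=C(C)C)C(C)(C)C(=O)C(C)(C)C2=O | intermediate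
14 | (1R,4R,5S,1'R)-tetracyclic 13-nor-C8 ketone, mixture of C9 epimers (cis- and trans-fused cyclobutane) | O=C1CC[C@H]2[C@@H](CC(C)C)C3=C(O[C@]2(C)CC[C@@H]2C1CC2(C)C)C(C)(C)C(=O)C(C)(C)C3=O | intermediate
15 | (1R,4R,5S,9S,1'R)-tetracyclic 13-nor-C8 ketone: ring A/B chroman-dione fused at C4–C5 to the cyclononanone, trans-fused 11,11-dimethylcyclobutane at C1/C9 | O=C1CC[C@H]2[C@@H](CC(C)C)C3=C(O[C@]2(C)CC[C@@H]2[C@@H]1CC2(C)C)C(C)(C)C(=O)C(C)(C)C3=O | intermediate
16 | Tomentodione B, (1R,4R,5S,9S,1'R), C8 exocyclic methylidene | C=C1CC[C@H]2[C@@H](CC(C)C)C3=C(O[C@]2(C)CC[C@@H]2[C@@H]1CC2(C)C)C(C)(C)C(=O)C(C)(C)C3=O | target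

Total step count: 7. Longest linear sequence: 7 steps (1 → 16); 4 and 5 enter at step 2.

Steps most likely to fail

1. Step 6 (Proposed new method). Several processes can defeat it:
   - the triplet vinyl ketone may decay by twisting or add to a second molecule before it reaches the remote alkene;
   - ring A may be excited after all and add to the homoprenyl alkene;
   - closure may follow the crossed sense or take the wrong C1 face.

   Fallback with known chemistry: the photochemical ring construction is given up, and the four- and nine-membered rings are taken from the chiral pool. The fallback sets out from 4 and 5, which are condensed as in step 2 to the alkylidene trione 6. This is heated (EDDA cat., MeCN, 60–80 °C) with commercial (−)-β-caryophyllene F1. A hetero-Diels–Alder reaction at the strained endocyclic (E)-C4=C5 alkene, the cycloaddition type by which caryophyllene-derived meroterpenoids are assembled, should give the target among C1' and conformer-derived diastereomers. These are separated by chromatography. The fallback returns to the route at 16.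

2. Step 2. The oxirane may be opened by the acidic trione or the ammonium acetate catalyst at 80 °C, the oxadiene may drain away by tautomerisation or by Michael addition of a second trione, and the endo/exo selectivity at C1' may be poor.

   Fallback: the acid-labile mask is exchanged for a diol. Setting out from 3, hydrolysis (cat. HClO4, THF–H2O) gives the 9,10-diol F2. The same Knoevenagel/hetero-Diels–Alder reaction with 4 and 5 should then give the diol adduct F3, since a diol tolerates the acidic medium and adds to the oxadiene only reversibly. Thiocarbonyldiimidazole (DMAP, PhMe, 80 °C) converts F3 into the cyclic thionocarbonate F4. Corey–Winter elimination (P(OMe)3, 110 °C) regenerates the trisubstituted alkene, and the sequence returns to the route at 8.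

3. Step 7. The ylide may add slowly to the C8 carbonyl beside the cyclobutane and enolise it instead. Forcing conditions may then bring in the ring-A carbonyls.

   Fallback: Peterson olefination in two stages. Setting out from 15, the weakly basic organocerium reagent from Me3SiCH2Li and CeCl3 (THF, −78 °C) should add to the enolisable ketone to give the β-hydroxysilane F5. Base-induced syn-elimination (KH, THF, rt) avoids acid, to which the caryophyllene-type cyclobutane is sensitive, and returns the route to 16.

Further compounds

F1 | step 6 | (−)-β-caryophyllene (purchased partner of the fallback) | C=C1CC/C=C(\C)CC[C@@H]2[C@@H]1CC2(C)C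
F2 | step 2 | (E)-9,10-dihydroxy-6,10-dimethylundec-5-en-2-one (racemic) | CC(C)(O)C(O)CC/C(C)=C/CCC(C)=O
F3 | step 2 | rel-(2R,3S,4R)-2-(3,4-dihydroxy-4-methylpentyl)-4-isobutyl-2,6,6,8,8-pentamethyl-3-(3-oxobutyl)-3,4-dihydro-2H-chromene-5,7(6H,8H)-dione (racemic, both carbinol epimers) | CC(=O)CC[C@H]1[C@@H](CC(C)C)C2=C(O[C@]1(C)CCC(O)C(C)(C)O)C(C)(C)C(=O)C(C)(C)C2=O
F4 | step 2 | cyclic thionocarbonate of F3 (5,5-dimethyl-2-thioxo-1,3-dioxolan-4-yl terminus) | CC(=O)CC[C@H]1[C@@H](CC(C)C)C2=C(O[C@]1(C)CCC3OC(=S)OC3(C)C)C(C)(C)C(=O)C(C)(C)C2=O
F5 | step 7 | C8 tertiary alcohol of 15 bearing a (trimethylsilyl)methyl group (β-hydroxysilane, C8 configuration open) | C[Si](C)(C)CC1(O)CC[C@H]2[C@@H](CC(C)C)C3=C(O[C@]2(C)CC[C@@H]2[C@@H]1CC2(C)C)C(C)(C)C(=O)C(C)(C)C3=O
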